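Take the leftover first: at 15 min the summer run has 0.116 M of its starting material not yet turned into target. How fast does that leftover go?

| flask | starting material | partner | time |
|---|---|---|---|
| summer | 0.250 M | 0.500 M |  |
| winter | 0.250 M | 0.750 M |  |
| noon | 0.750 M | 0.500 M |  |
| midnight | 0.250 M | 0.500 M | 38 min |

| summer run: time / min | summer run: [target] / M | winter run: time / min | winter run: [target] / M | noon run: time / min | noon run: [target] / M |
|---|---|---|---|---|---|
| 0.54 | 0.0026 | 0.54 | 7 × 10⁻⁴ | 0.54 | 0.0013 |
| 1.6 | 0.0066 | 1.6 | 0.0077 | 1.6 | 0.0130 |
| 3.1 | 0.0179 | 3.1 | 0.0215 | 3.1 | 0.0401 |
| 4.9 | 0.0388 | 4.9 | 0.0433 | 4.9 | 0.0798 |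
| 7.1 | 0.0618 | 7.1 | 0.0690 | 7.1 | 0.1322 |
| 9.5 | 0.0862 | 9.5 | 0.0922 | 9.5 | 0.1843 |
| 12 | 0.1090 | 12 | 0.1160 | 12 | 0.2348 |
| 15 | 0.1337 | 15 | 0.1400 | 15 | 0.2897 |

(standard deviation of a reading: 0.001 M)

- the power of [starting material] that the first rate follows, about the charge of the summer run; measure it at two percent of starting material made into target (one fixed amount of target, the same in the runs compared)
- the power of [partner] that the first rate follows, about the charge of the summer run; measure it at two percent of starting material made into target
- target in the midnight run at 38 min, as a share of the starting material charged

- Overall: starting material + partner -> target.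
- Constant volume, constant temperature.
- Bound and free are read together.
- An order is taken over about fifteen percent of the charge, up and down.

Run the summer flask slowly. At 1.6 min in the summer run, nearly all of the starting material is still leftover, yet from 0.54 min to that reading target climbs at 0.00377 M/min. Read that as a lag. From 7.1 min to 9.5 min the summer slope reads 0.0102 M/min, faster. Then it sags. Over the last summer interval it reads 0.00823 M/min, lower.

Set partner aside for the late stretch, as a working assumption. Starting material is the limiting reagent in the summer run, and the winter run, charged with 0.750 M of partner, reads 0.00800 M/min over its last interval, about the same as the summer slope.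

So divide the late summer slope by the mean leftover of that interval: 0.0640 /min, the clearing constant, the fraction of leftover turned per minute, here a reading at the summer charge. One summer interval earlier it reads 0.0598 /min. Midnight repeats the summer charge, so let the leftover decay at 0.0640 /min for the 23.0 min past the last reading. My own estimate for target in the midnight run, as a share of the starting material charged, is 89.3%.

The forecast gives an order of 0.42 in starting material (0.25 to 0.65), an order of 0.1 in partner (−0.1 to 0.3) and target at 89% of the charge in the midnight run (78% to 97%), adding that “possible inhibition argues for the lower end”.

The flask gives an order of 0.46 in starting material, an order of 0.25 in partner and target at 90.5% of the charge in the midnight run.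

    starting material ⇌ intermediate + by-product (0.09660 /min, 0.1860 /M/min)
    intermediate + partner → target (2.820 /M/min)
    2 starting material ⇌ idle substrate dimer, settled at all times (1.690 /M)
    2 partner ⇌ idle reagent dimer, settled at all times (10.30 /M)

The partner order stands above the forecast's 0.1; at the two-percent amount of target, the winter rate is 1.1 times the summer rate. Read the same way from the last two noon readings, the clearing constant is 0.0375 /min, lower than the summer 0.0640 /min. Decaying at that constant, the noon leftover reaches half its charge at 20.5 min; the noon flask gets there at 21.0 min.

Readings and results are calculated for substances that don't exist; the scatter is artificial.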